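**Retrosynthetic overview**
1. Last step: global debenzylation (three ArOBn and one CO2Bn) of a fully benzylated diaryl ether.
2. Diaryl ether C8–O bond by SNAr: an 8-fluoroisocoumarin (fluorine ortho to the coplanar lactone C=O) plus the hindered phenol of a protected 5-hydroxy-olivetolate.
3. Isocoumarin by 6-endo-dig cyclisation of a methyl 2-(hept-1-ynyl)benzoate, made by Sonogashira coupling; the benzoate comes from lithiation/carboxylation of 1-(benzyloxy)-3-bromo-5-fluorobenzene.
4. Phenol partner from olivetolic acid: tribenzylation, regioselective bromination, borylation/oxidation.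
5. Ring order: both benzene rings are bought; the pyranone ring is the only ring formed, and it is closed before the ether coupling.

Assumption: the target has no stereocentre (it is achiral), so no enantiocontrol is needed; olivetolic acid and 1-(benzyloxy)-3-bromo-5-fluorobenzene are taken as catalogue compounds.

**Route**

Step 1
Reactants: 1 olivetolic acid (2,4-dihydroxy-6-pentylbenzoic acid)
Product: 2 benzyl 2,4-bis(benzyloxy)-6-pentylbenzoate
Conditions: BnBr (3.6 equiv), K2CO3 (4.5 equiv), cat. TBAI, DMF, rt → 60 °C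
Reagents that add atoms: benzyl bromide (BrCc1ccccc1)
Why: Williamson-type SN2 O-alkylation of the carboxylate and both phenoxides; the carboxylate is esterified first at rt (so no decarboxylation) and warming benzylates the hydrogen-bonded 2-OH.

Step 2
Reactants: 2 benzyl 2,4-bis(benzyloxy)-6-pentylbenzoate
Product: 3 benzyl 4,6-bis(benzyloxy)-3-bromo-2-pentylbenzoate
Conditions: NBS (1.05 equiv), MeCN, 0 °C → rt, dark
Reagents that add atoms: N-bromosuccinimide (O=C1CCC(=O)N1Br)
Why: Electrophilic aromatic bromination goes para to the 2-benzyloxy and ortho to the 4-benzyloxy group (next to the pentyl chain) rather than to the more crowded carbon between the two benzyloxy groups, as with other 3,5-dialkoxy-alkylbenzenes.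

Step 3
Reactants: 3 benzyl 4,6-bis(benzyloxy)-3-bromo-2-pentylbenzoate
Product: 5 benzyl 4,6-bis(benzyloxy)-3-hydroxy-2-pentylbenzoate, via aryl pinacol boronate 4 (not isolated)
Conditions: HBpin (1.5 equiv), Et3N (3 equiv), Pd(OAc)2 (2 mol %), SPhos (4 mol %), dioxane, 90 °C; then 30% H2O2, 2 M NaOH, THF, 0 °C
Reagents that add atoms: hydrogen peroxide (OO); pinacolborane (CC1(C)OBOC1(C)C, boron of 4 only)
Why: Pd/SPhos-catalysed Miyaura-type borylation tolerates di-ortho-substituted electron-rich aryl bromides, and the boronate is oxidised in the same flask (1,2-aryl shift from boron to oxygen) while the hindered benzyl ester resists the cold base.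

Step 4
Reactants: 6 1-(benzyloxy)-3-bromo-5-fluorobenzene
Product: 8 methyl 4-(benzyloxy)-2-bromo-6-fluorobenzoate, via aryllithium 7 (not isolated)
Conditions: LDA (1.1 equiv), THF, −78 °C, 45 min; then ClCO2Me (1.5 equiv), −78 °C → rt
Reagents that add atoms: methyl chloroformate (COC(=O)Cl); lithium diisopropylamide ([Li]N(C(C)C)C(C)C, lithium of 7 only)
Why: Directed ortho-metalation: LDA removes the most acidic ring proton, the one flanked by F and Br, and at −78 °C the aryllithium is acylated by the chloroformate before benzyne formation or halogen dance.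

Step 5
Reactants: 8 methyl 4-(benzyloxy)-2-bromo-6-fluorobenzoate; 9 hept-1-yne
Product: 10 methyl 4-(benzyloxy)-2-fluoro-6-(hept-1-yn-1-yl)benzoate
Conditions: PdCl2(PPh3)2 (5 mol %), CuI (10 mol %), Et3N, DMF, 70 °C
Reagents that add atoms: none
Why: Sonogashira coupling; the C–Br bond is activated by the ortho ester, and Et3N is too weak a nucleophile to displace the fluoride.

Step 6
Reactants: 10 methyl 4-(benzyloxy)-2-fluoro-6-(hept-1-yn-1-yl)benzoate
Product: 11 6-(benzyloxy)-8-fluoro-3-pentyl-1H-isochromen-1-one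
Conditions: Ph3PAuCl/AgOTf (5 mol %), H2O (2 equiv), DCE, 60 °C
Reagents that add atoms: none
Why: Gold(I) π-activation of the alkyne triggers 6-endo-dig attack of the ester carbonyl oxygen on the distal, pentyl-bearing alkyne carbon; water then cleaves the O-methyl oxocarbenium and protodeauration gives the isocoumarin.

Step 7
Reactants: 5 benzyl 4,6-bis(benzyloxy)-3-hydroxy-2-pentylbenzoate; 11 6-(benzyloxy)-8-fluoro-3-pentyl-1H-isochromen-1-one
Product: 12 benzyl 4,6-bis(benzyloxy)-3-{[6-(benzyloxy)-1-oxo-3-pentyl-1H-isochromen-8-yl]oxy}-2-pentylbenzoate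
Conditions: Cs2CO3 (1.5 equiv), 4 Å MS, dry DMSO, 90 °C
Reagents that add atoms: none
Why: SNAr: the 8-fluorine is ortho to the ring-locked, coplanar lactone carbonyl that stabilises the Meisenheimer complex, and the caesium phenoxide in dry DMSO is nucleophilic enough despite its two ortho substituents while the lactone stays closed.

Step 8
Reactants: 12 benzyl 4,6-bis(benzyloxy)-3-{[6-(benzyloxy)-1-oxo-3-pentyl-1H-isochromen-8-yl]oxy}-2-pentylbenzoate
Product: 13 4,6-dihydroxy-3-[(6-hydroxy-1-oxo-3-pentyl-1H-isochromen-8-yl)oxy]-2-pentylbenzoic acid (target)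
Conditions: BCl3 (10 equiv), C6HMe5 (12 equiv), CH2Cl2, −78 → 0 °C; then MeOH, H2O, work-up below 25 °C
Reagents that add atoms: none
Why: Lewis-acid debenzylation: BCl3 ionises the three aryl benzyl ethers and the benzyl ester, pentamethylbenzene traps the benzyl cations by Friedel–Crafts alkylation, and the enol-lactone C=C that hydrogenolysis could reduce is untouched; no stereocentre is involved.

**Compound list**
1 | olivetolic acid (2,4-dihydroxy-6-pentylbenzoic acid) | CCCCCc1cc(O)cc(O)c1C(=O)O | starting material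
2 | benzyl 2,4-bis(benzyloxy)-6-pentylbenzoate | CCCCCc1cc(OCc2ccccc2)cc(OCc2ccccc2)c1C(=O)OCc1ccccc1 | intermediate
3 | benzyl 4,6-bis(benzyloxy)-3-bromo-2-pentylbenzoate | CCCCCc1c(Br)c(OCc2ccccc2)cc(OCc2ccccc2)c1C(=O)OCc1ccccc1 | intermediate
4 | benzyl 4,6-bis(benzyloxy)-2-pentyl-3-(4,4,5,5-tetramethyl-1,3,2-dioxaborolan-2-yl)benzoate | CCCCCc1c(B2OC(C)(C)C(C)(C)O2)c(OCc2ccccc2)cc(OCc2ccccc2)c1C(=O)OCc1ccccc1 | intermediate (not isolated)
5 | benzyl 4,6-bis(benzyloxy)-3-hydroxy-2-pentylbenzoate | CCCCCc1c(O)c(OCc2ccccc2)cc(OCc2ccccc2)c1C(=O)OCc1ccccc1 | intermediate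
6 | 1-(benzyloxy)-3-bromo-5-fluorobenzene | Fc1cc(Br)cc(OCc2ccccc2)c1 | starting material
7 | [4-(benzyloxy)-2-bromo-6-fluorophenyl]lithium | [Li]c1c(F)cc(OCc2ccccc2)cc1Br | intermediate (not isolated)
8 | methyl 4-(benzyloxy)-2-bromo-6-fluorobenzoate | COC(=O)c1c(F)cc(OCc2ccccc2)cc1Br | intermediate
9 | hept-1-yne | CCCCCC#C | starting material
10 | methyl 4-(benzyloxy)-2-fluoro-6-(hept-1-yn-1-yl)benzoate | CCCCCC#Cc1cc(OCc2ccccc2)cc(F)c1C(=O)OC | intermediate
11 | 6-(benzyloxy)-8-fluoro-3-pentyl-1H-isochromen-1-one | CCCCCc1cc2cc(OCc3ccccc3)cc(F)c2c(=O)o1 | intermediate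
12 | benzyl 4,6-bis(benzyloxy)-3-{[6-(benzyloxy)-1-oxo-3-pentyl-1H-isochromen-8-yl]oxy}-2-pentylbenzoate | CCCCCc1cc2cc(OCc3ccccc3)cc(Oc3c(OCc4ccccc4)cc(OCc4ccccc4)c(C(=O)OCc4ccccc4)c3CCCCC)c2c(=O)o1 | intermediate
13 | 4,6-dihydroxy-3-[(6-hydroxy-1-oxo-3-pentyl-1H-isochromen-8-yl)oxy]-2-pentylbenzoic acid | CCCCCc1cc2cc(O)cc(Oc3c(O)cc(O)c(C(=O)O)c3CCCCC)c2c(=O)o1 | target

**Step count**
Total: 8 steps. Longest linear sequence: 5 steps (1 → 2 → 3 → 5 → 12 → 13, or equally 6 → 8 → 10 → 11 → 12 → 13).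

**Three steps most likely to fail, with fallbacks**

Step 7 (SNAr of a di-ortho-substituted phenoxide on 11) is the riskiest: the lactone may not activate enough, or may be opened. The fallback moves the ether formation to an aldehyde-activated ring. It sets out from 6 and comes back to the route at 12. Lithiate 6 as in step 4 (aryllithium 7) but quench with DMF to give 4-(benzyloxy)-2-bromo-6-fluorobenzaldehyde F1. SNAr of F1 with phenol 5 (K2CO3, DMF, 80 °C) gives benzyl 4,6-bis(benzyloxy)-3-[5-(benzyloxy)-3-bromo-2-formylphenoxy]-2-pentylbenzoate F2. Sonogashira coupling of F2 with 9 gives benzyl 4,6-bis(benzyloxy)-3-[5-(benzyloxy)-2-formyl-3-(hept-1-yn-1-yl)phenoxy]-2-pentylbenzoate F3. Pinnick oxidation (NaClO2, NaH2PO4, 2-methyl-2-butene, t-BuOH/H2O) gives 4-(benzyloxy)-2-{3-[(benzyloxy)carbonyl]-4,6-bis(benzyloxy)-2-pentylphenoxy}-6-(hept-1-yn-1-yl)benzoic acid F4. Gold- or silver-catalysed 6-endo-dig cycloisomerisation of F4 (Ph3PAuCl/AgOTf cat., DCE) closes the lactone and gives 12.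

Step 3 (borylation/oxidation of a di-ortho-substituted, electron-rich bromide) may stall or give hydrodebromination. The fallback introduces the oxygen through a formyl group. It sets out from 2 and comes back at 5, bypassing 3. Vilsmeier–Haack formylation of 2 (POCl3, DMF, 70 °C) gives benzyl 4,6-bis(benzyloxy)-3-formyl-2-pentylbenzoate F5. Baeyer–Villiger (Dakin-type) oxidation with mCPBA in CH2Cl2 gives the aryl formate benzyl 4,6-bis(benzyloxy)-3-(formyloxy)-2-pentylbenzoate F6. Methanolysis of F6 (cat. K2CO3, MeOH, 0 °C) gives 5.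

Step 6 (gold-catalysed cyclisation of the methyl ester) may be sluggish or give some 5-exo product. The fallback uses a stoichiometric electrophile. It sets out from 10 and comes back at 11. Iodocyclisation of 10 with ICl (CH2Cl2, rt) gives 6-(benzyloxy)-8-fluoro-4-iodo-3-pentyl-1H-isochromen-1-one F7. Hydrodeiodination of F7 (Pd(OAc)2/PPh3 cat., HCO2Na, DMF, 60 °C) gives 11.

**Further compounds**
F1 | step 7 | 4-(benzyloxy)-2-bromo-6-fluorobenzaldehyde | O=Cc1c(F)cc(OCc2ccccc2)cc1Br
F2 | step 7 | benzyl 4,6-bis(benzyloxy)-3-[5-(benzyloxy)-3-bromo-2-formylphenoxy]-2-pentylbenzoate | CCCCCc1c(Oc2cc(OCc3ccccc3)cc(Br)c2C=O)c(OCc2ccccc2)cc(OCc2ccccc2)c1C(=O)OCc1ccccc1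
F3 | step 7 | benzyl 4,6-bis(benzyloxy)-3-[5-(benzyloxy)-2-formyl-3-(hept-1-yn-1-yl)phenoxy]-2-pentylbenzoate | CCCCCc1c(Oc2cc(OCc3ccccc3)cc(C#CCCCCC)c2C=O)c(OCc2ccccc2)cc(OCc2ccccc2)c1C(=O)OCc1ccccc1
F4 | step 7 | 4-(benzyloxy)-2-{3-[(benzyloxy)carbonyl]-4,6-bis(benzyloxy)-2-pentylphenoxy}-6-(hept-1-yn-1-yl)benzoic acid | CCCCCc1c(Oc2cc(OCc3ccccc3)cc(C#CCCCCC)c2C(=O)O)c(OCc2ccccc2)cc(OCc2ccccc2)c1C(=O)OCc1ccccc1
F5 | step 3 | benzyl 4,6-bis(benzyloxy)-3-formyl-2-pentylbenzoate | CCCCCc1c(C=O)c(OCc2ccccc2)cc(OCc2ccccc2)c1C(=O)OCc1ccccc1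
F6 | step 3 | benzyl 4,6-bis(benzyloxy)-3-(formyloxy)-2-pentylbenzoate | CCCCCc1c(OC=O)c(OCc2ccccc2)cc(OCc2ccccc2)c1C(=O)OCc1ccccc1
F7 | step 6 | 6-(benzyloxy)-8-fluoro-4-iodo-3-pentyl-1H-isochromen-1-one | CCCCCc1oc(=O)c2c(F)cc(OCc3ccccc3)cc2c1I
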